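**Retrosynthetic overview**
1. Target ⇐ (acetonide hydrolysis, O-debenzylation) ⇐ protected trans-lactone 26 ⇐ C3–CH2Ar bond: trans-selective alkylation of the (S)-4-(arylmethyl)butyrolactone 24 (anti arm) with benzylic bromide 14 (syn arm).
2. 24 ⇐ C5–O1 bond of the lactone: catalyst-controlled Baeyer–Villiger ring expansion of the Cs-symmetric 3-(arylmethyl)cyclobutanone 22; 22 ⇐ allylarene 20 + dichloroketene.
3. Enabling feature: in the lactone ring (O1, C2, C3, C4, C5), once the C3 benzyl is set aside, C4 carries two ring CH2 groups (C3 and C5). Excising O1 leaves a four-membered ketone (C2, C3, C4, C5) whose two α-CH2 groups are enantiotopic. Oxygen insertion on one side makes the C5–O1 bond and the C4 stereocentre together, and C4 then steers C3.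
4. Both arms (7S; anti on the C4-benzyl ring, syn on the C3-benzyl ring) ⇐ one N-arylacetyl oxazolidinone 7 + O-benzylvanillin 8, by boron syn-aldol and magnesium anti-aldol; 7 ⇐ methyl 5-bromovanillate 1.
5. Ring order: 1,3-dioxane acetonides (temporary) → cyclobutanone (temporary) → γ-lactone (key step) → dioxanes removed.

Key step: step 16

Remark on the chemistry: the SMILES fixes the lactone as 3S,4S (trans) and the arms as 7S,8S (anti, ring on the C4 benzyl) and 7S,8R (syn, ring on the C3 benzyl), with C7 the carbinol carbon and C8 the aryl-bearing carbon of each arm. Compounds 1, 5 and 8 are taken as catalogue compounds. The antipode of the chiral ligand in step 16 is the one that delivers the (S)-lactone. In names, G = 4-benzyloxy-3-methoxyphenyl.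

**Route**

Step 1
Reactants: 1 methyl 3-bromo-4-hydroxy-5-methoxybenzoate
Product: 2 methyl 4-benzyloxy-3-bromo-5-methoxybenzoate
Conditions: BnBr, K2CO3, DMF, 50 °C
Reagents that add atoms: benzyl bromide BrCc1ccccc1
Why: Williamson etherification of the acidic phenol masks it as a benzyl ether that should survive every step until the final hydrogenolysis.

Step 2
Reactants: 2 methyl 4-benzyloxy-3-bromo-5-methoxybenzoate
Product: 3 methyl 4-benzyloxy-3-(2-tert-butoxy-2-oxoethyl)-5-methoxybenzoate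
Conditions: BrZnCH2CO2t-Bu (commercial solution, 1.5 equiv), Pd2(dba)3 (2 mol%), XPhos (5 mol%), THF, 60 °C
Reagents that add atoms: tert-butyl 2-(bromozincio)acetate CC(C)(C)OC(=O)C[Zn]Br
Why: Palladium-catalysed Negishi-type α-arylation with the Reformatsky zinc enolate couples at the C–Br bond under neutral conditions that leave the methyl benzoate untouched, and it installs the carbon that becomes C8 of an arm.

Step 3
Reactants: 3 methyl 4-benzyloxy-3-(2-tert-butoxy-2-oxoethyl)-5-methoxybenzoate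
Product: 4 2-(2-benzyloxy-3-methoxy-5-methoxycarbonylphenyl)acetic acid
Conditions: TFA/CH2Cl2 (1:4), 0 °C → rt
Reagents that add atoms: none
Why: Acidolysis of the tert-butyl ester (E1 loss of isobutene) frees the arylacetic acid, while the methyl ester and the aryl benzyl ether tolerate brief cold TFA.

Step 4
Reactants: 4 2-(2-benzyloxy-3-methoxy-5-methoxycarbonylphenyl)acetic acid; 5 (S)-4-benzyloxazolidin-2-one
Product: 7 methyl 4-benzyloxy-3-{2-[(S)-4-benzyl-2-oxooxazolidin-3-yl]-2-oxoethyl}-5-methoxybenzoate, via mixed pivalic anhydride 6 (not isolated)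
Conditions: PivCl, Et3N, THF, −20 °C; then 5, LiCl, rt
Reagents that add atoms: none
Why: N-acylation of the oxazolidinone auxiliary through the mixed pivalic anhydride (Et3N/LiCl protocol) attaches the auxiliary without touching its stereocentre.

Step 5
Reactants: 7 methyl 4-benzyloxy-3-{2-[(S)-4-benzyl-2-oxooxazolidin-3-yl]-2-oxoethyl}-5-methoxybenzoate; 8 4-benzyloxy-3-methoxybenzaldehyde
Product: 11 (S)-4-benzyl-3-[(2S,3S)-2-(2-benzyloxy-3-methoxy-5-methoxycarbonylphenyl)-3-G-3-hydroxypropanoyl]oxazolidin-2-one (syn adduct), via Z-boron enolate 9 (not isolated), via boron aldolate 10 (not isolated)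
Conditions: Bu2BOTf, i-Pr2NEt, CH2Cl2, −78 → 0 °C; 8, −78 → 0 °C; then pH 7 buffer, MeOH, 30% H2O2, 0 °C
Reagents that add atoms: none
Why: Evans boron syn-aldol reaction, in which the Z-dibutylboron enolate reacts through a Zimmerman–Traxler chair on the enolate face dictated by the (S)-benzyl auxiliary, should set C7 as S and the α-carbon as S in the acyl chain (syn), the configuration of the arm destined for the C3-benzyl ring.

Step 6
Reactants: 11 syn adduct
Product: 12 (1S,2R)-2-[2-benzyloxy-5-(hydroxymethyl)-3-methoxyphenyl]-1-G-propane-1,3-diol (syn triol)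
Conditions: LiBH4 (4 equiv), MeOH (4 equiv), THF, 0 → 40 °C
Reagents that add atoms: none
Why: Borohydride reduction cleaves the N-acyloxazolidinone to the primary alcohol and reduces the methyl benzoate to the benzylic alcohol in one operation without touching C7 or C8 (C8 becomes R only through the change in CIP priorities).

Step 7
Reactants: 12 syn triol
Product: 13 {4-benzyloxy-3-methoxy-5-[(4S,5R)-4-G-2,2-dimethyl-1,3-dioxan-5-yl]phenyl}methanol
Conditions: 2,2-dimethoxypropane, PPTS (cat.), acetone, rt; aq. NH4Cl work-up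
Reagents that add atoms: 2,2-dimethoxypropane COC(C)(C)OC
Why: Thermodynamic acetalisation protects the 1,3-diol as the six-membered acetonide and leaves the remote benzylic primary alcohol free.

Step 8
Reactants: 13 {4-benzyloxy-3-methoxy-5-[(4S,5R)-4-G-2,2-dimethyl-1,3-dioxan-5-yl]phenyl}methanol
Product: 14 (4S,5R)-5-[2-benzyloxy-5-(bromomethyl)-3-methoxyphenyl]-4-G-2,2-dimethyl-1,3-dioxane
Conditions: CBr4, PPh3, 2,6-lutidine, CH2Cl2, 0 °C
Reagents that add atoms: tetrabromomethane BrC(Br)(Br)Br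
Why: Appel bromination under buffered, non-acidic conditions converts the benzylic alcohol into the bromide electrophile without opening the acetonide.

Step 9
Reactants: 7 methyl 4-benzyloxy-3-{2-[(S)-4-benzyl-2-oxooxazolidin-3-yl]-2-oxoethyl}-5-methoxybenzoate; 8 4-benzyloxy-3-methoxybenzaldehyde
Product: 16 (S)-4-benzyl-3-[(2R,3S)-2-(2-benzyloxy-3-methoxy-5-methoxycarbonylphenyl)-3-G-3-hydroxypropanoyl]oxazolidin-2-one (anti adduct), via TMS ether 15 (not isolated)
Conditions: MgCl2 (20 mol%), Et3N, TMSCl, EtOAc, rt; then MeOH, TFA (cat.), rt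
Reagents that add atoms: none
Why: Magnesium-halide-catalysed Evans anti-aldol reaction, in which the chelated magnesium Z-enolate adds to the non-enolisable aryl aldehyde through a boat transition state on the enolate face opposite to that of the boron reaction and is turned over by O-silylation, should again give C7 as S but the opposite configuration at the α-carbon ((2R,3S), anti).

Step 10
Reactants: 16 anti adduct
Product: 17 (1S,2S)-2-[2-benzyloxy-5-(hydroxymethyl)-3-methoxyphenyl]-1-G-propane-1,3-diol (anti triol)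
Conditions: LiBH4 (4 equiv), MeOH (4 equiv), THF, 0 → 40 °C
Reagents that add atoms: none
Why: The same borohydride reduction removes the auxiliary and reduces the benzoate, the two stereocentres being untouched.

Step 11
Reactants: 17 anti triol
Product: 18 {4-benzyloxy-3-methoxy-5-[(4S,5S)-4-G-2,2-dimethyl-1,3-dioxan-5-yl]phenyl}methanol
Conditions: 2,2-dimethoxypropane, PPTS (cat.), acetone, rt; aq. NH4Cl work-up
Reagents that add atoms: 2,2-dimethoxypropane COC(C)(C)OC
Why: Acetalisation gives the trans-4,5-diaryl (diequatorial) dioxane, the thermodynamically preferred isomer and therefore the arm best suited to the Lewis-acidic steps ahead.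

Step 12
Reactants: 18 {4-benzyloxy-3-methoxy-5-[(4S,5S)-4-G-2,2-dimethyl-1,3-dioxan-5-yl]phenyl}methanol
Product: 19 (4S,5S)-5-[2-benzyloxy-5-(bromomethyl)-3-methoxyphenyl]-4-G-2,2-dimethyl-1,3-dioxane
Conditions: CBr4, PPh3, 2,6-lutidine, CH2Cl2, 0 °C
Reagents that add atoms: tetrabromomethane BrC(Br)(Br)Br
Why: Appel bromination as in step 8 gives the benzylic bromide for chain extension.

Step 13
Reactants: 19 (4S,5S)-5-[2-benzyloxy-5-(bromomethyl)-3-methoxyphenyl]-4-G-2,2-dimethyl-1,3-dioxane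
Product: 20 (4S,5S)-5-(5-allyl-2-benzyloxy-3-methoxyphenyl)-4-G-2,2-dimethyl-1,3-dioxane
Conditions: vinylmagnesium bromide, CuI (10 mol%), THF, −20 → 0 °C
Reagents that add atoms: vinylmagnesium bromide C=C[Mg]Br
Why: Copper-catalysed sp3–sp2 cross-coupling of a benzylic bromide with a vinyl Grignard reagent gives the allylarene, and the substrate carries no group that the Grignard reagent would attack.

Step 14
Reactants: 20 (4S,5S)-5-(5-allyl-2-benzyloxy-3-methoxyphenyl)-4-G-2,2-dimethyl-1,3-dioxane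
Product: 21 2,2-dichloro-3-{[4-benzyloxy-3-methoxy-5-((4S,5S)-4-G-2,2-dimethyl-1,3-dioxan-5-yl)phenyl]methyl}cyclobutan-1-one (both C3 epimers)
Conditions: Cl3CCOCl, Zn–Cu couple, POCl3, Et2O, rt
Reagents that add atoms: trichloroacetyl chloride ClC(Cl)(Cl)C(Cl)=O
Why: Thermal [2+2] cycloaddition of dichloroketene generated in situ to the terminal alkene is regioselective for the 2,2-dichloro-3-substituted cyclobutanone (carbonyl carbon to the terminal CH2), and the new ring stereocentre is of no consequence because it is erased in step 15.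

Step 15
Reactants: 21 2,2-dichloro-3-(arylmethyl)cyclobutanone
Product: 22 3-{[4-benzyloxy-3-methoxy-5-((4S,5S)-4-G-2,2-dimethyl-1,3-dioxan-5-yl)phenyl]methyl}cyclobutan-1-one
Conditions: Zn dust, NH4Cl, MeOH, rt
Reagents that add atoms: none
Why: Zinc-mediated reductive dechlorination of the α,α-dichloroketone under near-neutral conditions gives the cyclobutanone with a local mirror plane and should leave benzyl ethers and acetonide intact.

Step 16
Reactants: 22 3-{[4-benzyloxy-3-methoxy-5-((4S,5S)-4-G-2,2-dimethyl-1,3-dioxan-5-yl)phenyl]methyl}cyclobutan-1-one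
Product: 24 (S)-4-{[4-benzyloxy-3-methoxy-5-((4S,5S)-4-G-2,2-dimethyl-1,3-dioxan-5-yl)phenyl]methyl}dihydrofuran-2(3H)-one, via Criegee adduct 23 (not isolated)
Conditions: Sc(OTf)3 (10 mol%), chiral N,N′-dioxide ligand (12 mol%), m-CPBA (1.2 equiv), EtOAc, −20 °C
Reagents that add atoms: m-chloroperbenzoic acid OOC(=O)c1cccc(Cl)c1
Why: Baeyer–Villiger oxidation: the chiral scandium Lewis acid activates the cyclobutanone carbonyl, m-CPBA adds to give Criegee adduct 23, and the ring CH2 antiperiplanar to the O–O bond migrates from carbon to oxygen with loss of 3-chlorobenzoate, which creates the CH2–O bond of the lactone. The closest known reaction type is the catalytic enantioselective Baeyer–Villiger desymmetrisation of prochiral 3-substituted cyclobutanones, 3-benzyl members included, with chiral Lewis or Brønsted acids and a peracid or H2O2. The γ-lactone is closed by ring enlargement, a 1,2-shift that turns the four-membered carbocycle into the five-membered oxacycle and is driven by release of the strain of the four-membered ketone. The stereocentre C4 of the lactone, prochiral in 22, should be fixed as S by the catalyst, which decides which of the two α-CH2 groups (enantiotopic within the ring, diastereotopic only through the remote arm) migrates. The step needs this group selectivity and chemoselectivity over oxidation of the benzyloxy arenes; the local Cs symmetry of the 3-monosubstituted cyclobutanone removes any regiochemical question because both migrations give the same constitution, and the strained ketone should react at a temperature at which the arenes are inert to the peracid.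

Step 17
Reactants: 24 (S)-4-(arylmethyl)butyrolactone with anti arm; 14 (4S,5R)-5-[2-benzyloxy-5-(bromomethyl)-3-methoxyphenyl]-4-G-2,2-dimethyl-1,3-dioxane
Product: 26 (3S,4S)-3-{[4-benzyloxy-3-methoxy-5-((4S,5R)-4-G-2,2-dimethyl-1,3-dioxan-5-yl)phenyl]methyl}-4-{[4-benzyloxy-3-methoxy-5-((4S,5S)-4-G-2,2-dimethyl-1,3-dioxan-5-yl)phenyl]methyl}dihydrofuran-2(3H)-one, via lithium enolate 25 (not isolated)
Conditions: LiHMDS, THF, −78 °C; then 14, DMPU, −78 → −30 °C
Reagents that add atoms: none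
Why: Alkylation of the lithium enolate of a β-substituted γ-butyrolactone occurs anti to the C4 substituent, so the benzylic bromide should enter trans and set C3 as S (substrate control by C4, the standard dibenzylbutyrolactone alkylation).

Step 18
Reactants: 26 protected bis-acetonide lactone
Product: 27 (3S,4S)-3-{[4-benzyloxy-3-((1S,2R)-1-G-1,3-dihydroxypropan-2-yl)-5-methoxyphenyl]methyl}-4-{[4-benzyloxy-3-((1S,2S)-1-G-1,3-dihydroxypropan-2-yl)-5-methoxyphenyl]methyl}dihydrofuran-2(3H)-one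
Conditions: AcOH/H2O/THF (3:1:1), 35 °C
Reagents that add atoms: none
Why: Mild aqueous acid hydrolyses both acetonides through the acetal carbon–oxygen bond (oxocarbenium at the Me2C centre), so the benzylic C7–O bonds and their configuration should not be disturbed and the lactone is stable.

Step 19
Reactants: 27 tetra-O-benzyl tetraol
Product: 28 CNP0113972.1 (target)
Conditions: H2 (1 atm), 10% Pd/C, EtOAc/EtOH, rt
Reagents that add atoms: none
Why: Palladium-catalysed hydrogenolysis cleaves the four aryl benzyl ethers, which react much faster than the secondary benzylic alcohols under neutral conditions, to release the four phenols of the target.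

**Compound list**
1 | methyl 3-bromo-4-hydroxy-5-methoxybenzoate | COC(=O)c1cc(Br)c(O)c(OC)c1 | starting material
2 | methyl 4-benzyloxy-3-bromo-5-methoxybenzoate | COC(=O)c1cc(Br)c(OCc2ccccc2)c(OC)c1 | intermediate
3 | methyl 4-benzyloxy-3-(2-tert-butoxy-2-oxoethyl)-5-methoxybenzoate | COC(=O)c1cc(CC(=O)OC(C)(C)C)c(OCc2ccccc2)c(OC)c1 | intermediate
4 | 2-(2-benzyloxy-3-methoxy-5-methoxycarbonylphenyl)acetic acid | COC(=O)c1cc(CC(=O)O)c(OCc2ccccc2)c(OC)c1 | intermediate
5 | (S)-4-benzyloxazolidin-2-one | O=C1N[C@@H](Cc2ccccc2)CO1 | starting material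
6 | mixed pivalic anhydride of 4 (formed in situ) | COC(=O)c1cc(CC(=O)OC(=O)C(C)(C)C)c(OCc2ccccc2)c(OC)c1 | intermediate
7 | methyl 4-benzyloxy-3-{2-[(S)-4-benzyl-2-oxooxazolidin-3-yl]-2-oxoethyl}-5-methoxybenzoate | COC(=O)c1cc(CC(=O)N2[C@@H](Cc3ccccc3)COC2=O)c(OCc2ccccc2)c(OC)c1 | intermediate
8 | 4-benzyloxy-3-methoxybenzaldehyde | COc1cc(C=O)ccc1OCc1ccccc1 | starting material
9 | Z-dibutylboron enolate of 7 (formed in situ) | CCCCB(CCCC)O/C(=C\c1cc(C(=O)OC)cc(OC)c1OCc1ccccc1)N1[C@@H](Cc2ccccc2)COC1=O | intermediate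
10 | dibutylboron aldolate of the syn adduct (formed in situ) | COc1cc([C@@H](OB(CCCC)CCCC)[C@@H](C(=O)N2[C@@H](Cc3ccccc3)COC2=O)c2cc(C(=O)OC)cc(OC)c2OCc2ccccc2)ccc1OCc1ccccc1 | intermediate
11 | (S)-4-benzyl-3-[(2S,3S)-2-(2-benzyloxy-3-methoxy-5-methoxycarbonylphenyl)-3-G-3-hydroxypropanoyl]oxazolidin-2-one | COc1cc([C@@H](O)[C@@H](C(=O)N2[C@@H](Cc3ccccc3)COC2=O)c2cc(C(=O)OC)cc(OC)c2OCc2ccccc2)ccc1OCc1ccccc1 | intermediate
12 | (1S,2R)-2-[2-benzyloxy-5-(hydroxymethyl)-3-methoxyphenyl]-1-G-propane-1,3-diol | COc1cc([C@@H](O)[C@@H](CO)c2cc(CO)cc(OC)c2OCc2ccccc2)ccc1OCc1ccccc1 | intermediate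
13 | {4-benzyloxy-3-methoxy-5-[(4S,5R)-4-G-2,2-dimethyl-1,3-dioxan-5-yl]phenyl}methanol | COc1cc([C@H]2OC(C)(C)OC[C@H]2c2cc(CO)cc(OC)c2OCc2ccccc2)ccc1OCc1ccccc1 | intermediate
14 | (4S,5R)-5-[2-benzyloxy-5-(bromomethyl)-3-methoxyphenyl]-4-G-2,2-dimethyl-1,3-dioxane | COc1cc([C@H]2OC(C)(C)OC[C@H]2c2cc(CBr)cc(OC)c2OCc2ccccc2)ccc1OCc1ccccc1 | intermediate
15 | O-trimethylsilyl ether of the anti adduct (formed in situ) | COc1cc([C@@H](O[Si](C)(C)C)[C@H](C(=O)N2[C@@H](Cc3ccccc3)COC2=O)c2cc(C(=O)OC)cc(OC)c2OCc2ccccc2)ccc1OCc1ccccc1 | intermediate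
16 | (S)-4-benzyl-3-[(2R,3S)-2-(2-benzyloxy-3-methoxy-5-methoxycarbonylphenyl)-3-G-3-hydroxypropanoyl]oxazolidin-2-one | COc1cc([C@@H](O)[C@H](C(=O)N2[C@@H](Cc3ccccc3)COC2=O)c2cc(C(=O)OC)cc(OC)c2OCc2ccccc2)ccc1OCc1ccccc1 | intermediate
17 | (1S,2S)-2-[2-benzyloxy-5-(hydroxymethyl)-3-methoxyphenyl]-1-G-propane-1,3-diol | COc1cc([C@@H](O)[C@H](CO)c2cc(CO)cc(OC)c2OCc2ccccc2)ccc1OCc1ccccc1 | intermediate
18 | {4-benzyloxy-3-methoxy-5-[(4S,5S)-4-G-2,2-dimethyl-1,3-dioxan-5-yl]phenyl}methanol | COc1cc([C@H]2OC(C)(C)OC[C@@H]2c2cc(CO)cc(OC)c2OCc2ccccc2)ccc1OCc1ccccc1 | intermediate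
19 | (4S,5S)-5-[2-benzyloxy-5-(bromomethyl)-3-methoxyphenyl]-4-G-2,2-dimethyl-1,3-dioxane | COc1cc([C@H]2OC(C)(C)OC[C@@H]2c2cc(CBr)cc(OC)c2OCc2ccccc2)ccc1OCc1ccccc1 | intermediate
20 | (4S,5S)-5-(5-allyl-2-benzyloxy-3-methoxyphenyl)-4-G-2,2-dimethyl-1,3-dioxane | COc1cc([C@H]2OC(C)(C)OC[C@@H]2c2cc(CC=C)cc(OC)c2OCc2ccccc2)ccc1OCc1ccccc1 | intermediate
21 | 2,2-dichloro-3-{[4-benzyloxy-3-methoxy-5-((4S,5S)-4-G-2,2-dimethyl-1,3-dioxan-5-yl)phenyl]methyl}cyclobutan-1-one (both C3 epimers) | COc1cc([C@H]2OC(C)(C)OC[C@@H]2c2cc(CC3CC(=O)C3(Cl)Cl)cc(OC)c2OCc2ccccc2)ccc1OCc1ccccc1 | intermediate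
22 | 3-{[4-benzyloxy-3-methoxy-5-((4S,5S)-4-G-2,2-dimethyl-1,3-dioxan-5-yl)phenyl]methyl}cyclobutan-1-one | COc1cc([C@H]2OC(C)(C)OC[C@@H]2c2cc(CC3CC(=O)C3)cc(OC)c2OCc2ccccc2)ccc1OCc1ccccc1 | intermediate
23 | Criegee adduct of 22 with m-CPBA (formed in situ; ring configuration not defined) | COc1cc([C@H]2OC(C)(C)OC[C@@H]2c2cc(CC3CC(O)(OOC(=O)c4cccc(Cl)c4)C3)cc(OC)c2OCc2ccccc2)ccc1OCc1ccccc1 | intermediate
24 | (S)-4-{[4-benzyloxy-3-methoxy-5-((4S,5S)-4-G-2,2-dimethyl-1,3-dioxan-5-yl)phenyl]methyl}dihydrofuran-2(3H)-one | COc1cc([C@H]2OC(C)(C)OC[C@@H]2c2cc(C[C@@H]3COC(=O)C3)cc(OC)c2OCc2ccccc2)ccc1OCc1ccccc1 | intermediate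
25 | lithium enolate of 24 (formed in situ) | COc1cc([C@H]2OC(C)(C)OC[C@@H]2c2cc(C[C@@H]3COC(O[Li])=C3)cc(OC)c2OCc2ccccc2)ccc1OCc1ccccc1 | intermediate
26 | (3S,4S)-3-{[4-benzyloxy-3-methoxy-5-((4S,5R)-4-G-2,2-dimethyl-1,3-dioxan-5-yl)phenyl]methyl}-4-{[4-benzyloxy-3-methoxy-5-((4S,5S)-4-G-2,2-dimethyl-1,3-dioxan-5-yl)phenyl]methyl}dihydrofuran-2(3H)-one | COc1cc([C@H]2OC(C)(C)OC[C@@H]2c2cc(C[C@@H]3COC(=O)[C@H]3Cc3cc(OC)c(OCc4ccccc4)c([C@@H]4COC(C)(C)O[C@@H]4c4ccc(OCc5ccccc5)c(OC)c4)c3)cc(OC)c2OCc2ccccc2)ccc1OCc1ccccc1 | intermediate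
27 | tetra-O-benzyl ether of the target (all four alcohols free) | COc1cc([C@@H](O)[C@H](CO)c2cc(C[C@@H]3COC(=O)[C@H]3Cc3cc(OC)c(OCc4ccccc4)c([C@H](CO)[C@H](O)c4ccc(OCc5ccccc5)c(OC)c4)c3)cc(OC)c2OCc2ccccc2)ccc1OCc1ccccc1 | intermediate
28 | CNP0113972.1 | COc1cc([C@@H](O)[C@H](CO)c2cc(C[C@@H]3COC(=O)[C@H]3Cc3cc(OC)c(O)c([C@H](CO)[C@H](O)c4ccc(O)c(OC)c4)c3)cc(OC)c2O)ccc1O | target

**Step count and risks**

Total step count: 19. Longest linear sequence: 15 steps (steps 1–4, 9–16, 17–19).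

Steps most likely to fail:

1. Step 9. The α-aryl imide is more acidic than the substrates on which the magnesium-catalysed anti-aldol is usually run, so erosion of the anti preference, epimerisation at the α-carbon or retro-aldol cleavage may occur. The fallback corrects the syn series thermodynamically. It sets out from 11: LiOH/H2O2 (THF/H2O, 0 °C) removes the auxiliary to give (2S,3S)-2-(2-benzyloxy-3-methoxy-5-methoxycarbonylphenyl)-3-G-3-hydroxypropanoic acid F1. 2-Methoxypropene/PPTS closes this to the cis-(5S,6S)-5,6-diaryl-2,2-dimethyl-1,3-dioxan-4-one F2. Catalytic DBU (CH2Cl2, rt) equilibrates the acidic C5–H, the future C8, to the diequatorial trans-(5R,6S)-dioxanone F3. LiBH4/MeOH then reduces the dioxanone carbonyl and the benzoate, and the sequence comes back to the route at 17.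

2. Step 16. On this large substrate the catalyst may discriminate poorly between the two α-methylene groups, which would give the C4-epimeric lactone as a diastereomer that is hard to separate, or the Lewis acid may open the acetonide. The fallback builds the stereocentre by asymmetric hydrogenation. It sets out from 18: MnO2 (CH2Cl2) gives 4-benzyloxy-3-methoxy-5-[(4S,5S)-4-G-2,2-dimethyl-1,3-dioxan-5-yl]benzaldehyde F4. Stobbe condensation with dimethyl succinate (t-BuOK, t-BuOH) gives the (E)-4-aryl-3-(methoxycarbonyl)but-3-enoic acid F5. Rhodium(I)/chiral bisphosphine hydrogenation (H2, MeOH, Et3N), which leaves benzyl ethers alone, gives the (S)-4-aryl-3-(methoxycarbonyl)butanoic acid F6. Reduction of the ester in the carboxylate salt with Ca(BH4)2 (EtOH) gives the (S)-4-aryl-3-(hydroxymethyl)butanoic acid F7, which lactonises on mild acidification, and the sequence comes back to the route at 24.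

3. Step 17. The electron-rich benzylic bromide 14 may decompose by ionisation before it is alkylated, the SN2 reaction between two bulky partners may be slow, and the enolate may be alkylated twice. The fallback replaces alkylation by aldol condensation and conjugate reduction. It sets out from 13 and 24: MnO2 converts 13 into 4-benzyloxy-3-methoxy-5-[(4S,5R)-4-G-2,2-dimethyl-1,3-dioxan-5-yl]benzaldehyde F8. Enolate 25 (from 24, LiHMDS, −78 °C) adds to F8 to give the 3-[aryl(hydroxy)methyl] lactone F9 (mixture at the two new centres). MsCl/Et3N gives its mesylate F10, and DBU eliminates to the (E)-3-arylidene lactone F11. Conjugate reduction (NaBH4, NiCl2·6H2O, MeOH/THF, 0 °C) followed by DBU equilibration of C3 to the trans isomer comes back to the route at 26.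

Further compounds
F1 | step 9 | (2S,3S)-2-(2-benzyloxy-3-methoxy-5-methoxycarbonylphenyl)-3-G-3-hydroxypropanoic acid | COc1cc([C@@H](O)[C@@H](C(=O)O)c2cc(C(=O)OC)cc(OC)c2OCc2ccccc2)ccc1OCc1ccccc1
F2 | step 9 | methyl 4-benzyloxy-3-[(5S,6S)-6-G-2,2-dimethyl-4-oxo-1,3-dioxan-5-yl]-5-methoxybenzoate (cis) | COc1cc([C@H]2OC(C)(C)OC(=O)[C@H]2c2cc(C(=O)OC)cc(OC)c2OCc2ccccc2)ccc1OCc1ccccc1
F3 | step 9 | methyl 4-benzyloxy-3-[(5R,6S)-6-G-2,2-dimethyl-4-oxo-1,3-dioxan-5-yl]-5-methoxybenzoate (trans) | COc1cc([C@H]2OC(C)(C)OC(=O)[C@@H]2c2cc(C(=O)OC)cc(OC)c2OCc2ccccc2)ccc1OCc1ccccc1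
F4 | step 16 | 4-benzyloxy-3-methoxy-5-[(4S,5S)-4-G-2,2-dimethyl-1,3-dioxan-5-yl]benzaldehyde | COc1cc([C@H]2OC(C)(C)OC[C@@H]2c2cc(C=O)cc(OC)c2OCc2ccccc2)ccc1OCc1ccccc1
F5 | step 16 | (E)-4-aryl-3-(methoxycarbonyl)but-3-enoic acid (Stobbe half-ester, anti arm) | COc1cc([C@H]2OC(C)(C)OC[C@@H]2c2cc(/C=C(\CC(=O)O)C(=O)OC)cc(OC)c2OCc2ccccc2)ccc1OCc1ccccc1
F6 | step 16 | (S)-4-aryl-3-(methoxycarbonyl)butanoic acid (anti arm) | COc1cc([C@H]2OC(C)(C)OC[C@@H]2c2cc(C[C@H](C(=O)OC)CC(=O)O)cc(OC)c2OCc2ccccc2)ccc1OCc1ccccc1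
F7 | step 16 | (S)-4-aryl-3-(hydroxymethyl)butanoic acid (anti arm) | COc1cc([C@H]2OC(C)(C)OC[C@@H]2c2cc(C[C@H](CO)CC(=O)O)cc(OC)c2OCc2ccccc2)ccc1OCc1ccccc1
F8 | step 17 | 4-benzyloxy-3-methoxy-5-[(4S,5R)-4-G-2,2-dimethyl-1,3-dioxan-5-yl]benzaldehyde | COc1cc([C@H]2OC(C)(C)OC[C@H]2c2cc(C=O)cc(OC)c2OCc2ccccc2)ccc1OCc1ccccc1
F9 | step 17 | 3-[aryl(hydroxy)methyl] aldol adduct of 24 and F8 (mixture at the two new centres) | COc1cc([C@H]2OC(C)(C)OC[C@@H]2c2cc(C[C@@H]3COC(=O)C3C(O)c3cc(OC)c(OCc4ccccc4)c([C@@H]4COC(C)(C)O[C@@H]4c4ccc(OCc5ccccc5)c(OC)c4)c3)cc(OC)c2OCc2ccccc2)ccc1OCc1ccccc1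
F10 | step 17 | mesylate of F9 | COc1cc([C@H]2OC(C)(C)OC[C@@H]2c2cc(C[C@@H]3COC(=O)C3C(OS(C)(=O)=O)c3cc(OC)c(OCc4ccccc4)c([C@@H]4COC(C)(C)O[C@@H]4c4ccc(OCc5ccccc5)c(OC)c4)c3)cc(OC)c2OCc2ccccc2)ccc1OCc1ccccc1
F11 | step 17 | (E)-3-arylidene-4-(arylmethyl)butyrolactone | COc1cc([C@H]2OC(C)(C)OC[C@@H]2c2cc(C[C@@H]3COC(=O)/C3=C/c3cc(OC)c(OCc4ccccc4)c([C@@H]4COC(C)(C)O[C@@H]4c4ccc(OCc5ccccc5)c(OC)c4)c3)cc(OC)c2OCc2ccccc2)ccc1OCc1ccccc1
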